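**Retrosynthetic overview**
- Both indole rings are made last and together: twofold N-arylation of a hydrazone on a bis(4-bromophenyl) core, then Fischer indolisation with 3,3-dimethylpent-4-enal.
- The E-styryl arm comes from a Heck arylation of a vinyl group on the quaternary carbon; the vinyl group comes from a formyl group (Wittig).
- The cyclohexene is the first ring formed, by ring-closing metathesis of an acyclic α-quaternary aldehyde; the two indole rings follow.
- Key step: a stereospecific 1,2-shift (Meinwald/semipinacol) of an enantiopure trisubstituted epoxide, in which the α-aryl allyl carbon migrates onto the tertiary carbon and creates the aryl-CH/quaternary-C bond with both stereocentres.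
- The epoxide comes from Shi epoxidation of a skipped triene, itself made by iridium-catalysed allyl–alkenyl coupling of an aryl vinyl carbinol with an alkenyltrifluoroborate.

Assumption: hex-5-yn-2-one and 3,3-dimethylpent-4-enal are taken as catalogue compounds, and the facial sense of the chiral catalysts in steps 4 and 5 is taken from published models (the antipodal catalyst is used if one proves opposite).

**Route**

Step 1
Reactants: 1 1-bromo-4-iodobenzene; 2 acrolein
Product: 4 rac-1-(4-bromophenyl)prop-2-en-1-ol, via 4-bromophenylmagnesium chloride 3 (not isolated)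
Conditions: i-PrMgCl·LiCl (1.05 equiv), THF, −20 °C; then 2, −78 → 0 °C; aq NH4Cl
Reagents that add atoms: none
Why: Iodine–magnesium exchange is selective for C–I over C–Br and the aryl Grignard reagent adds 1,2 to acrolein (Grignard addition); the racemate suffices because step 4 is enantioconvergent.

Step 2
Reactants: 5 hex-5-yn-2-one
Product: 6 2-methylhex-1-en-5-yne
Conditions: Ph3PCH3Br, KOtBu, Et2O, 0 °C → rt; distilled and used as a solution
Reagents that add atoms: methyltriphenylphosphonium bromide C[P+](c1ccccc1)(c1ccccc1)c1ccccc1.[Br-]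
Why: Wittig methylenation of an unhindered methyl ketone, with an ylide too weakly basic to deprotonate the terminal alkyne.

Step 3
Reactants: 6 2-methylhex-1-en-5-yne
Product: 9 potassium [(1E)-2,5-dimethylhexa-1,5-dien-1-yl]trifluoroborate, via alkenyldimethylalane 7 (not isolated), via alkenyl pinacol boronate 8 (not isolated)
Conditions: Me3Al (2 equiv), Cp2ZrCl2 (20 mol%), CH2Cl2, 0 °C → rt; i-PrOBpin, −78 °C → rt; KHF2, MeOH–H2O, rt
Reagents that add atoms: trimethylaluminium C[Al](C)C; 2-isopropoxy-4,4,5,5-tetramethyl-1,3,2-dioxaborolane CC(C)OB1OC(C)(C)C(C)(C)O1; potassium hydrogen difluoride [K+].F.[F-]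
Why: Negishi zirconium-catalysed syn-carboalumination of the terminal alkyne fixes the E trisubstituted alkene (the 1,1-disubstituted alkene is inert), and alkenyl transfer from aluminium to boron followed by KHF2 exchange gives the stable trifluoroborate with retention of geometry.

Step 4
Reactants: 4 rac-1-(4-bromophenyl)prop-2-en-1-ol; 9 potassium [(1E)-2,5-dimethylhexa-1,5-dien-1-yl]trifluoroborate
Product: 10 1-bromo-4-[(3R,4E)-5,8-dimethylnona-1,4,8-trien-3-yl]benzene
Conditions: [Ir(cod)Cl]2 (4 mol%), (S)-N-(dinaphtho[2,1-d:1′,2′-f][1,3,2]dioxaphosphepin-4-yl)dibenzo[b,f]azepine (16 mol%), KHF2, CF3CO2H, n-Bu4NBr, 1,4-dioxane, 25 °C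
Reagents that add atoms: none
Why: Iridium-catalysed enantioconvergent allylic substitution (Carreira-type allyl–alkenyl coupling), in which the ligand-bound allyl-iridium complex is attacked at its benzylic terminus on one face, setting the benzylic stereocentre (R) while the E alkene is transferred unchanged.

Step 5
Reactants: 10 1-bromo-4-[(3R,4E)-5,8-dimethylnona-1,4,8-trien-3-yl]benzene
Product: 11 (2S,3S)-3-[(1S)-1-(4-bromophenyl)prop-2-en-1-yl]-2-methyl-2-(3-methylbut-3-en-1-yl)oxirane
Conditions: ent-Shi ketone (L-fructose-type, made from L-sorbose, 30 mol%), Oxone (2KHSO5·KHSO4·K2SO4), K2CO3, n-Bu4NHSO4, MeCN–CH2(OMe)2–aq Na2B4O7 buffer (pH 10.5), 0 °C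
Reagents that add atoms: potassium peroxymonosulfate (Oxone, KHSO5) [K+].[O-]S(=O)(=O)OO
Why: Shi asymmetric epoxidation, in which the chiral dioxirane reacts fastest with the E-trisubstituted alkene (vinyl and 1,1-disubstituted alkenes are poor substrates) and its spiro transition state sets both epoxide carbons (2S,3S) under catalyst control.

Step 6
Reactants: 11 (2S,3S)-3-[(1S)-1-(4-bromophenyl)prop-2-en-1-yl]-2-methyl-2-(3-methylbut-3-en-1-yl)oxirane
Product: 12 (2S)-2-[(1S)-1-(4-bromophenyl)prop-2-en-1-yl]-2,5-dimethylhex-5-enal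
Conditions: MeAl(OC6H2-2,6-tBu2-4-Br)2 (MABR, 20 mol%), CH2Cl2, −78 → −40 °C
Reagents that add atoms: none
Why: Proposed new method: a Meinwald-type 1,2-shift in which a stereogenic α-aryl allyl carbon is the migrating group; the bulky aluminium Lewis acid binds the epoxide oxygen, the tertiary C–O bond ionises, and the secondary carbon migrates anti to the leaving oxygen (retention at the migrating carbon, inversion at the tertiary terminus) in preference to hydride because aryl and vinyl stabilise its bridging transition state, so the aryl-CH/quaternary-C bond and the quaternary stereocentre form with transfer of both epoxide and benzylic chirality; the closest known reaction type is the MABR-promoted rearrangement of trisubstituted epoxides and epoxy silyl ethers to α-quaternary aldehydes by alkyl shift.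

Step 7
Reactants: 12 (2S)-2-[(1S)-1-(4-bromophenyl)prop-2-en-1-yl]-2,5-dimethylhex-5-enal
Product: 13 (1S,2S)-2-(4-bromophenyl)-1,4-dimethylcyclohex-3-ene-1-carbaldehyde
Conditions: second-generation Grubbs catalyst RuCl2(=CHPh)(PCy3)(H2IMes) (5 mol%), CH2Cl2 (0.01 M), 40 °C
Reagents that add atoms: none
Why: Ring-closing metathesis of the vinyl and isopropenyl groups closes the cyclohexene at its trisubstituted C=C with loss of ethene and touches neither stereocentre, so aryl and formyl end up cis.

Step 8
Reactants: 13 (1S,2S)-2-(4-bromophenyl)-1,4-dimethylcyclohex-3-ene-1-carbaldehyde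
Product: 14 1-bromo-4-[(1R,6R)-6-ethenyl-3,6-dimethylcyclohex-2-en-1-yl]benzene
Conditions: Ph3PCH3Br, KOtBu, THF, 0 °C → rt
Reagents that add atoms: methyltriphenylphosphonium bromide C[P+](c1ccccc1)(c1ccccc1)c1ccccc1.[Br-]
Why: Wittig methylenation of a non-enolisable quaternary aldehyde, which cannot epimerise.

Step 9
Reactants: 14 1-bromo-4-[(1R,6R)-6-ethenyl-3,6-dimethylcyclohex-2-en-1-yl]benzene; 1 1-bromo-4-iodobenzene
Product: 15 1-bromo-4-[(E)-2-[(1R,2R)-2-(4-bromophenyl)-1,4-dimethylcyclohex-3-en-1-yl]ethenyl]benzene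
Conditions: Pd(OAc)2 (5 mol%), n-Bu4NCl, NaHCO3, DMF, 70 °C
Reagents that add atoms: none
Why: Heck reaction under ligand-free Jeffery conditions, where C–I reacts far faster than either C–Br, the aryl group adds to the terminal carbon, and β-hydride elimination can only give the E-styrene because the allylic carbon is quaternary.

Step 10
Reactants: 15 1-bromo-4-[(E)-2-[(1R,2R)-2-(4-bromophenyl)-1,4-dimethylcyclohex-3-en-1-yl]ethenyl]benzene; 16 3,3-dimethylpent-4-enal
Product: 19 5-[(E)-2-{(1R,2R)-1,4-dimethyl-2-[3-(2-methylbut-3-en-2-yl)-1H-indol-5-yl]cyclohex-3-en-1-yl}ethenyl]-3-(2-methylbut-3-en-2-yl)-1H-indole (target), via bis(benzophenone hydrazone) 17 (not isolated), via bis(aldehyde hydrazone) 18 (not isolated)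
Conditions: Ph2C=NNH2 (2.4 equiv), Pd(OAc)2 (4 mol%), Xantphos (6 mol%), NaOtBu, toluene, 90 °C; then 16 (3 equiv), TsOH·H2O, EtOH, 70 °C
Reagents that add atoms: benzophenone hydrazone NN=C(c1ccccc1)c1ccccc1
Why: Twofold Buchwald–Hartwig N-arylation of benzophenone hydrazone, acid-mediated hydrazone exchange and Fischer indolisation in one flask, where a para-substituted arylhydrazine can only give the 5-substituted indole and the aldehyde CH2 becomes C3 bearing the 1,1-dimethylallyl group with C2 unsubstituted.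

**Compound list**

1 | 1-bromo-4-iodobenzene | Brc1ccc(I)cc1 | starting material
2 | acrolein (prop-2-enal) | C=CC=O | starting material
3 | 4-bromophenylmagnesium chloride (not isolated) | Brc1ccc([Mg]Cl)cc1 | intermediate
4 | rac-1-(4-bromophenyl)prop-2-en-1-ol | C=CC(O)c1ccc(Br)cc1 | intermediate
5 | hex-5-yn-2-one | CC(=O)CCC#C | starting material
6 | 2-methylhex-1-en-5-yne | C=C(C)CCC#C | intermediate
7 | [(1E)-2,5-dimethylhexa-1,5-dien-1-yl]dimethylaluminium (not isolated) | C=C(C)CC/C(C)=C/[Al](C)C | intermediate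
8 | 2-[(1E)-2,5-dimethylhexa-1,5-dien-1-yl]-4,4,5,5-tetramethyl-1,3,2-dioxaborolane (not isolated) | C=C(C)CC/C(C)=C/B1OC(C)(C)C(C)(C)O1 | intermediate
9 | potassium [(1E)-2,5-dimethylhexa-1,5-dien-1-yl]trifluoroborate | C=C(C)CC/C(C)=C/[B-](F)(F)F.[K+] | intermediate
10 | 1-bromo-4-[(3R,4E)-5,8-dimethylnona-1,4,8-trien-3-yl]benzene | C=C[C@@H](c1ccc(Br)cc1)/C=C(\C)CCC(C)=C | intermediate
11 | (2S,3S)-3-[(1S)-1-(4-bromophenyl)prop-2-en-1-yl]-2-methyl-2-(3-methylbut-3-en-1-yl)oxirane | C=C[C@@H](c1ccc(Br)cc1)[C@@H]1O[C@@]1(C)CCC(C)=C | intermediate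
12 | (2S)-2-[(1S)-1-(4-bromophenyl)prop-2-en-1-yl]-2,5-dimethylhex-5-enal | O=C[C@@](C)(CCC(C)=C)[C@@H](C=C)c1ccc(Br)cc1 | intermediate
13 | (1S,2S)-2-(4-bromophenyl)-1,4-dimethylcyclohex-3-ene-1-carbaldehyde | O=C[C@@]1(C)CCC(C)=C[C@H]1c1ccc(Br)cc1 | intermediate
14 | 1-bromo-4-[(1R,6R)-6-ethenyl-3,6-dimethylcyclohex-2-en-1-yl]benzene | C=C[C@@]1(C)CCC(C)=C[C@H]1c1ccc(Br)cc1 | intermediate
15 | 1-bromo-4-[(E)-2-[(1R,2R)-2-(4-bromophenyl)-1,4-dimethylcyclohex-3-en-1-yl]ethenyl]benzene | Brc1ccc(/C=C/[C@@]2(C)CCC(C)=C[C@H]2c2ccc(Br)cc2)cc1 | intermediate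
16 | 3,3-dimethylpent-4-enal | C=CC(C)(C)CC=O | starting material
17 | bis(benzophenone hydrazone) of the (1R,2R) core, N-aryl on both rings (not isolated) | C(=NNc1ccc(/C=C/[C@@]2(C)CCC(C)=C[C@H]2c2ccc(NN=C(c3ccccc3)c3ccccc3)cc2)cc1)(c1ccccc1)c1ccccc1 | intermediate
18 | bis(3,3-dimethylpent-4-enal arylhydrazone) of the (1R,2R) core (not isolated) | C=CC(C)(C)CC=NNc1ccc(/C=C/[C@@]2(C)CCC(C)=C[C@H]2c2ccc(NN=CCC(C)(C)C=C)cc2)cc1 | intermediate
19 | 5-[(E)-2-{(1R,2R)-1,4-dimethyl-2-[3-(2-methylbut-3-en-2-yl)-1H-indol-5-yl]cyclohex-3-en-1-yl}ethenyl]-3-(2-methylbut-3-en-2-yl)-1H-indole | C=CC(C)(C)c1c[nH]c2ccc(/C=C/[C@@]3(C)CCC(C)=C[C@H]3c3ccc4[nH]cc(C(C)(C)C=C)c4c3)cc12 | target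

**Step count and risks**

Total step count: 10. Longest linear sequence: 9 (5 → 6 → 9 → 10 → 11 → 12 → 13 → 14 → 15 → 19); step 1 is the only side branch.

The three steps most likely to fail:

Step 6 (the proposed new 1,2-shift). Risks are a competing hydride shift to the ketone and loss of stereochemical fidelity at the migrating benzylic carbon. The fallback uses known chemistry, sets out from 1 and comes back at 13. Heck coupling of 1 with isoprene F1 (Pd(OAc)2, n-Bu4NCl, NaHCO3, DMF, 80 °C) gives 1-bromo-4-[(1E)-3-methylbuta-1,3-dien-1-yl]benzene F2. An enantioselective Diels–Alder reaction of F2 with methacrolein F3, catalysed by a triflimide-activated o-tolyl oxazaborolidine from diphenylprolinol (CH2Cl2, −78 → −40 °C), then gives 13 directly. The 1-aryl and 3-methyl groups both direct to the required regiochemistry, and the endo formyl adduct (aryl cis to formyl) is the expected major product, to be separated from any exo isomer. Steps 2 to 7 are bypassed.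

Step 10 (twofold indolisation). Risks are acid-promoted loss or migration of the 1,1-dimethylallyl group and isomerisation of the ring alkene. The fallback avoids acid, sets out from 15 and comes back at 19. Palladium-catalysed amination of 15 with ammonia (Pd[P(o-tol)3]2, Josiphos CyPF-tBu, NaOtBu, NH3 in 1,4-dioxane) gives 4-[(E)-2-[(1R,2R)-2-(4-aminophenyl)-1,4-dimethylcyclohex-3-en-1-yl]ethenyl]aniline F4. Ortho-iodination of both aniline rings (BnNMe3·ICl2, CaCO3, CH2Cl2–MeOH, 0 °C) gives 4-[(E)-2-[(1R,2R)-2-(4-amino-3-iodophenyl)-1,4-dimethylcyclohex-3-en-1-yl]ethenyl]-2-iodoaniline F5. Palladium-catalysed annulation of F5 with aldehyde 16 (Pd(OAc)2, DABCO, DMF, 85 °C; enamine formation then intramolecular Heck cyclisation) builds both 3-substituted indoles and returns 19. The electron-rich styrene may compete in the iodination, so this fallback carries its own risk.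

Step 4 (iridium-catalysed allyl–alkenyl coupling). The risk is low reactivity or selectivity of the β,β-disubstituted alkenyltrifluoroborate. The fallback sets out from 4 and from boronate 8 (isolated after step 3 without the KHF2 treatment) and comes back at 10. 1,3-Transposition of 4 (Ph3SiOReO3 cat., Et2O, 0 °C) gives (2E)-3-(4-bromophenyl)prop-2-en-1-ol F6. Phosphorylation (ClP(O)(OEt)2, Et3N, DMAP, CH2Cl2) gives (2E)-3-(4-bromophenyl)prop-2-en-1-yl diethyl phosphate F7. Copper-catalysed SN2′-selective enantioselective allylic substitution of F7 with 8 (chiral sulfonate-bearing N-heterocyclic carbene, CuCl, NaOMe, THF, rt) then gives 10.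

**Further compounds**

F1 | step 6 | isoprene (2-methylbuta-1,3-diene) | C=CC(C)=C
F2 | step 6 | 1-bromo-4-[(1E)-3-methylbuta-1,3-dien-1-yl]benzene | C=C(C)/C=C/c1ccc(Br)cc1
F3 | step 6 | methacrolein (2-methylprop-2-enal) | C=C(C)C=O
F4 | step 10 | 4-[(E)-2-[(1R,2R)-2-(4-aminophenyl)-1,4-dimethylcyclohex-3-en-1-yl]ethenyl]aniline | Nc1ccc(/C=C/[C@@]2(C)CCC(C)=C[C@H]2c2ccc(N)cc2)cc1
F5 | step 10 | 4-[(E)-2-[(1R,2R)-2-(4-amino-3-iodophenyl)-1,4-dimethylcyclohex-3-en-1-yl]ethenyl]-2-iodoaniline | Nc1ccc(/C=C/[C@@]2(C)CCC(C)=C[C@H]2c2ccc(N)c(I)c2)cc1I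
F6 | step 4 | (2E)-3-(4-bromophenyl)prop-2-en-1-ol | OC/C=C/c1ccc(Br)cc1
F7 | step 4 | (2E)-3-(4-bromophenyl)prop-2-en-1-yl diethyl phosphate | CCOP(=O)(OCC)OC/C=C/c1ccc(Br)cc1
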